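**Strategy.** The dihydropyran ring is opened at its C3–C4 bond (chroman numbering). The benzylic carbon C4 and the carbinol carbon C3 are vicinal, so both can come from carbonyl carbons: an aryl aldehyde (C4) and an α-aryloxyisobutyrate ester (C3), already linked through O1 and the quaternary C2. A low-valent titanium oxo-ester coupling of McMurry type joins them in one operation, closing the pyran ring as a cyclic enol ether that is hydrolysed to the chroman-3-one. The C3 stereocentre then follows from CBS reduction. The precursor is an acyclic aryl ether of MOM-protected 2,4,6-trihydroxybenzaldehyde; the benzoyl (C8) and geranyl (C6) groups are attached afterwards.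

Key step: step 3

Remark: chroman numbering (O1, C2, C3, C4, C4a, C5 to C8, C8a) is used for all bicyclic compounds; the single stereocentre C3 of the target is (R); compounds 1, 3, 9 and 13 are taken as commercial.

**Step 1**
Reactants: 1 2,4,6-trihydroxybenzaldehyde
Product: 2 2-hydroxy-4,6-bis(methoxymethoxy)benzaldehyde
Conditions: MOMCl (2.2 equiv), iPr2NEt, CH2Cl2, 0 °C to rt
Reagents that add atoms: chloromethyl methyl ether, COCCl
Why: Base-mediated O-alkylation (MOM acetal formation) of the two non-chelated phenols; the 2-OH is held in a hydrogen bond to the aldehyde and should stay free, which singles out the oxygen that later becomes O1.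

**Step 2**
Reactants: 2 2-hydroxy-4,6-bis(methoxymethoxy)benzaldehyde; 3 ethyl 2-bromo-2-methylpropanoate
Product: 4 ethyl 2-[2-formyl-3,5-bis(methoxymethoxy)phenoxy]-2-methylpropanoate
Conditions: Cs2CO3, DMF, 70 °C
Reagents that add atoms: none
Why: Williamson ether synthesis at the carbonyl-activated tertiary bromide by the only free phenoxide installs O1–C2 with its geminal methyl groups and the ester carbon that becomes C3; neither partner has an enolisable position, so aldol-type side reactions are excluded.

**Step 3**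
Reactants: 4 ethyl 2-[2-formyl-3,5-bis(methoxymethoxy)phenoxy]-2-methylpropanoate
Product: 6 5,7-bis(methoxymethoxy)-2,2-dimethylchroman-3-one, via 3-ethoxy-2H-chromene enol ether 5 (not isolated)
Conditions: TiCl3, Zn dust, DME, reflux, slow addition of 4 at high dilution; then 1 M aq HCl, THF, 0 °C
Reagents that add atoms: water, O
Why: Low-valent titanium reduces the aryl aldehyde, the only readily reducible carbonyl, to a titanium-bound ketyl at C4, which adds to the inductively activated α-aryloxy ester carbonyl C3 in a 6-exo-trig closure of the ring O1–C2–C3–C4–C4a–C8a; deoxygenation on titanium then gives the cyclic enol ether 5 with the new C3=C4 bond. The closest known reaction type is the McMurry keto-ester cyclisation to cyclic enol ethers and cycloalkanones. No stereocentre is formed here: mild acid hydrolysis of the enol ether, which should be much faster than cleavage of the aryl MOM acetals, leaves C3 as a prochiral ketone. The step needs intramolecular aldehyde–ester coupling to win over intermolecular aldehyde–aldehyde coupling, which slow addition at high dilution and the geminal dimethyl group at C2 (favouring the folded conformer) should secure. The ester is not reduced on its own under these conditions, so the aryl–O1 and O1–C2 bonds should stay intact.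

**Step 4**
Reactants: 6 5,7-bis(methoxymethoxy)-2,2-dimethylchroman-3-one
Product: 7 (3R)-5,7-bis(methoxymethoxy)-2,2-dimethylchroman-3-ol
Conditions: (S)-2-methyl-CBS-oxazaborolidine (15 mol%), BH3·SMe2, THF, −20 °C; MeOH quench
Reagents that add atoms: none
Why: Corey–Bakshi–Shibata reduction, in which the (S)-oxazaborolidine–borane complex binds the ketone with the quaternary C2 as the large and the C4 methylene as the small flank and delivers hydride to the face that gives the (R)-carbinol at C3, the only stereocentre of the target.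

**Step 5**
Reactants: 7 (3R)-5,7-bis(methoxymethoxy)-2,2-dimethylchroman-3-ol
Product: 8 (3R)-8-bromo-5,7-bis(methoxymethoxy)-2,2-dimethylchroman-3-ol
Conditions: NBS (1.0 equiv), CH2Cl2, −78 to −20 °C
Reagents that add atoms: N-bromosuccinimide, O=C1CCC(=O)N1Br
Why: Electrophilic aromatic bromination of the electron-rich ring, expected at C8 (flanked by the ring oxygen O1 and one MOM ether) in preference to the more crowded C6 between two MOM ethers, as is usual for 5,7-dialkoxychromans such as protected flavan-3-ols.

**Step 6**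
Reactants: 8 (3R)-8-bromo-5,7-bis(methoxymethoxy)-2,2-dimethylchroman-3-ol; 9 N-methoxy-N-methylbenzamide
Product: 12 [(3R)-3,5,7-trihydroxy-2,2-dimethylchroman-8-yl](phenyl)methanone, via dilithiated aryllithium alkoxide 10 (not isolated), via bis-MOM aryl ketone 11 (not isolated)
Conditions: n-BuLi (2.1 equiv), THF, −78 °C; 9, −78 to 0 °C; then 3 M HCl, MeOH, 45 °C
Reagents that add atoms: none
Why: Deprotonation of the alcohol and bromine–lithium exchange give the C8 aryllithium, which is acylated once by the Weinreb amide (Weinreb ketone synthesis, stable chelated adduct); the acidic methanol quench releases the ketone and cleaves both aryl MOM acetals while no acid-sensitive alkene is yet present.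

**Step 7**
Reactants: 12 [(3R)-3,5,7-trihydroxy-2,2-dimethylchroman-8-yl](phenyl)methanone; 13 geranyl bromide
Product: 14 [(3R)-6-[(2E)-3,7-dimethylocta-2,6-dien-1-yl]-3,5,7-trihydroxy-2,2-dimethylchroman-8-yl](phenyl)methanone (CNP0186586.1)
Conditions: DBU (1.1 equiv), THF, 0 °C to rt
Reagents that add atoms: none
Why: C-Alkylation of the ambident phenoxide of the acylphloroglucinol core at C6, its only unsubstituted ring carbon lying between the two phenols, by SN2 displacement on the primary allylic bromide, which keeps the (E)-geometry of the geranyl chain; this is the established way to C-geranylate acylphloroglucinols.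

**Compound list**
1 | 2,4,6-trihydroxybenzaldehyde | O=Cc1c(O)cc(O)cc1O | starting material
2 | 2-hydroxy-4,6-bis(methoxymethoxy)benzaldehyde | O=Cc1c(O)cc(OCOC)cc1OCOC | intermediate
3 | ethyl 2-bromo-2-methylpropanoate | CCOC(=O)C(C)(C)Br | starting material
4 | ethyl 2-[2-formyl-3,5-bis(methoxymethoxy)phenoxy]-2-methylpropanoate | CCOC(=O)C(C)(C)Oc1cc(OCOC)cc(OCOC)c1C=O | intermediate
5 | 3-ethoxy-5,7-bis(methoxymethoxy)-2,2-dimethyl-2H-chromene | CCOC1=Cc2c(OCOC)cc(OCOC)cc2OC1(C)C | intermediate
6 | 5,7-bis(methoxymethoxy)-2,2-dimethylchroman-3-one | CC1(C)Oc2cc(OCOC)cc(OCOC)c2CC1=O | intermediate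
7 | (3R)-5,7-bis(methoxymethoxy)-2,2-dimethylchroman-3-ol | COCOc1cc(OCOC)c2c(c1)OC(C)(C)[C@H](O)C2 | intermediate
8 | (3R)-8-bromo-5,7-bis(methoxymethoxy)-2,2-dimethylchroman-3-ol | COCOc1cc(OCOC)c2c(c1Br)OC(C)(C)[C@H](O)C2 | intermediate
9 | N-methoxy-N-methylbenzamide | CON(C)C(=O)c1ccccc1 | starting material
10 | lithium (3R)-8-lithio-5,7-bis(methoxymethoxy)-2,2-dimethylchroman-3-olate | [Li]c1c(OCOC)cc(OCOC)c2c1OC(C)(C)[C@H](O[Li])C2 | intermediate
11 | [(3R)-3-hydroxy-5,7-bis(methoxymethoxy)-2,2-dimethylchroman-8-yl](phenyl)methanone | COCOc1cc(OCOC)c2c(c1C(=O)c1ccccc1)OC(C)(C)[C@H](O)C2 | intermediate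
12 | [(3R)-3,5,7-trihydroxy-2,2-dimethylchroman-8-yl](phenyl)methanone | Oc1cc(O)c2c(c1C(=O)c1ccccc1)OC(C)(C)[C@H](O)C2 | intermediate
13 | geranyl bromide [(2E)-1-bromo-3,7-dimethylocta-2,6-diene] | CC(C)=CCC/C(C)=C/CBr | starting material
14 | [(3R)-6-[(2E)-3,7-dimethylocta-2,6-dien-1-yl]-3,5,7-trihydroxy-2,2-dimethylchroman-8-yl](phenyl)methanone | CC(C)=CCC/C(C)=C/Cc1c(O)c2c(c(C(=O)c3ccccc3)c1O)OC(C)(C)[C@H](O)C2 | target

**Total steps:** 7. **Longest linear sequence:** 7 steps (1 to 14).

**Steps most likely to fail**

1. Step 3 (titanium oxo-ester ring closure). Intermolecular reductive coupling of the aldehyde (pinacol and stilbene formation) may outrun attack on the hindered ester carbonyl, and the Lewis-acidic titanium and zinc salts may strip MOM groups. The fallback sets out from 2 and returns at 7; it closes the same C3–C4 bond by olefin metathesis and sets C3 by asymmetric epoxidation. Phenol 2 is O-allylated at the tertiary terminus with tert-butyl 2-methylbut-3-en-2-yl carbonate and catalytic Pd(PPh3)4 in THF to give 2-[(2-methylbut-3-en-2-yl)oxy]-4,6-bis(methoxymethoxy)benzaldehyde F1. Wittig methylenation (Ph3PCH3Br, KOtBu, THF) gives 1,5-bis(methoxymethoxy)-3-[(2-methylbut-3-en-2-yl)oxy]-2-vinylbenzene F2. Ring-closing metathesis with the second-generation Grubbs catalyst in CH2Cl2 at 40 °C should give 5,7-bis(methoxymethoxy)-2,2-dimethyl-2H-chromene F3. Jacobsen epoxidation with the (R,R)-(salen)MnCl catalyst [salen = N,N'-bis(3,5-di-tert-butylsalicylidene)-1,2-cyclohexanediamine], NaOCl and 4-phenylpyridine N-oxide should give (3R,4R)-3,4-epoxy-5,7-bis(methoxymethoxy)-2,2-dimethylchroman F4. This acid-labile epoxide is reduced without purification with LiAlH4 in THF at 0 °C, hydride entering at the benzylic C4, to give 7.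

2. Step 7 (C-geranylation). O-Alkylation of the phenoxide and dearomatising over-alkylation may compete with the wanted C6-alkylation in the last step. The fallback sets out from 8 and returns at 14; it introduces the geranyl group by directed metalation before the ketone exists. Bromide 8 is treated with n-BuLi (2.1 equiv, THF, −78 °C) and benzaldehyde to give (3R)-8-[hydroxy(phenyl)methyl]-5,7-bis(methoxymethoxy)-2,2-dimethylchroman-3-ol F5 (both epimers at the new carbinol carbon). n-BuLi (3.2 equiv, THF, 0 °C) then lithiates C6 between the two MOM ethers; transmetalation with CuI and alkylation with 13 should give (3R)-6-[(2E)-3,7-dimethylocta-2,6-dien-1-yl]-8-[hydroxy(phenyl)methyl]-5,7-bis(methoxymethoxy)-2,2-dimethylchroman-3-ol F6. MnO2 in CH2Cl2 oxidises only the diaryl carbinol, giving [(3R)-6-[(2E)-3,7-dimethylocta-2,6-dien-1-yl]-3-hydroxy-5,7-bis(methoxymethoxy)-2,2-dimethylchroman-8-yl](phenyl)methanone F7. Dilute HCl in MeOH at rt then removes the MOM groups to give 14.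

3. Step 5 (bromination). Bromination may lack site selectivity between C8 and C6 or run on to the dibromide. The fallback sets out from 7 and returns at 12; it blocks C6 with silicon and uses directed metalation instead of electrophilic substitution. n-BuLi (2.2 equiv, THF, 0 °C) removes the hydroxyl proton and lithiates C6 between the two MOM ethers; Me3SiCl gives trimethyl{[(3R)-5,7-bis(methoxymethoxy)-2,2-dimethyl-6-(trimethylsilyl)chroman-3-yl]oxy}silane F8. With C6 blocked, s-BuLi/TMEDA (THF, −78 °C) can lithiate the ring only at C8, and 9 gives [(3R)-5,7-bis(methoxymethoxy)-2,2-dimethyl-6-(trimethylsilyl)-3-(trimethylsilyloxy)chroman-8-yl](phenyl)methanone F9. 3 M HCl in MeOH at 45 °C removes both MOM groups and the silyl ether and protodesilylates C6, giving 12.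

**Further compounds**
F1 | step 3 | 2-[(2-methylbut-3-en-2-yl)oxy]-4,6-bis(methoxymethoxy)benzaldehyde | C=CC(C)(C)Oc1cc(OCOC)cc(OCOC)c1C=O
F2 | step 3 | 1,5-bis(methoxymethoxy)-3-[(2-methylbut-3-en-2-yl)oxy]-2-vinylbenzene | C=CC(C)(C)Oc1cc(OCOC)cc(OCOC)c1C=C
F3 | step 3 | 5,7-bis(methoxymethoxy)-2,2-dimethyl-2H-chromene | COCOc1cc(OCOC)c2c(c1)OC(C)(C)C=C2
F4 | step 3 | (3R,4R)-3,4-epoxy-5,7-bis(methoxymethoxy)-2,2-dimethylchroman | COCOc1cc(OCOC)c2c(c1)OC(C)(C)[C@@H]1O[C@@H]12
F5 | step 7 | (3R)-8-[hydroxy(phenyl)methyl]-5,7-bis(methoxymethoxy)-2,2-dimethylchroman-3-ol | COCOc1cc(OCOC)c2c(c1C(O)c1ccccc1)OC(C)(C)[C@H](O)C2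
F6 | step 7 | (3R)-6-[(2E)-3,7-dimethylocta-2,6-dien-1-yl]-8-[hydroxy(phenyl)methyl]-5,7-bis(methoxymethoxy)-2,2-dimethylchroman-3-ol | CC(C)=CCC/C(C)=C/Cc1c(OCOC)c2c(c(C(O)c3ccccc3)c1OCOC)OC(C)(C)[C@H](O)C2
F7 | step 7 | [(3R)-6-[(2E)-3,7-dimethylocta-2,6-dien-1-yl]-3-hydroxy-5,7-bis(methoxymethoxy)-2,2-dimethylchroman-8-yl](phenyl)methanone | CC(C)=CCC/C(C)=C/Cc1c(OCOC)c2c(c(C(=O)c3ccccc3)c1OCOC)OC(C)(C)[C@H](O)C2
F8 | step 5 | trimethyl{[(3R)-5,7-bis(methoxymethoxy)-2,2-dimethyl-6-(trimethylsilyl)chroman-3-yl]oxy}silane | COCOc1c([Si](C)(C)C)c(OCOC)c2c(c1)OC(C)(C)[C@H](O[Si](C)(C)C)C2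
F9 | step 5 | [(3R)-5,7-bis(methoxymethoxy)-2,2-dimethyl-6-(trimethylsilyl)-3-(trimethylsilyloxy)chroman-8-yl](phenyl)methanone | COCOc1c([Si](C)(C)C)c(OCOC)c2c(c1C(=O)c1ccccc1)OC(C)(C)[C@H](O[Si](C)(C)C)C2
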